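The retrosynthesis first cuts the N1–acyl imide bond (to (E)-dodec-2-enoyl chloride and the N–H tetramic acid), then the ring bond C2–C3, re-attaching C2 to the oxygen on C4 (to a 5-(2-oxopropylidene)oxazolidin-2-one), then the carbamate O–C and N–C bonds (to a γ-amino ynone and CO2), and last the C(sp)–acetyl bond and the C≡C unit (to N-Boc-D-leucine).
Enabling feature: in the pyrrolidine-2,4-dione ring the lactam carbon C2 sits between N1 and C3, and C3 is the central carbon of the 1,3-diketone formed by C4 and the acetyl C=O. Moving C2 from C3 to the C4 oxygen gives an isomeric cyclic enol carbamate, and the two rings are linked through one isocyanate/diketonate pair.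
Forward: the leucine carboxyl becomes a terminal alkyne, the alkyne is acetylated, CO2 closes the oxazolidinone (a temporary ring), base turns it into the pyrrolidine-2,4-dione (the only ring of the target) with the 3-acetyl group already present, and N-acylation attaches the C12 chain last.
Stereochemistry: the single stereocentre (C5, R) is the α-carbon of N-Boc-D-leucine and no bond to it is made or broken; the E-olefin comes in with (E)-dodec-2-enoic acid.

Key step: step 6

Remark: 3-acyl tetramic acids are tautomeric mixtures; they are named and drawn here as the 4-hydroxy enol form used for the target.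

Step 1
Reactants: 1 N-Boc-D-leucine [(2R)-2-[(tert-butoxycarbonyl)amino]-4-methylpentanoic acid]
Product: 2 tert-butyl N-[(2R)-1-[methoxy(methyl)amino]-4-methyl-1-oxopentan-2-yl]carbamate (Weinreb amide of 1)
Conditions: MeNHOMe·HCl (1.2 equiv), EDC·HCl (1.2 equiv), HOBt (cat.), N-methylmorpholine (2.5 equiv), CH2Cl2, 0 °C → rt
Reagents that add atoms: N,O-dimethylhydroxylamine hydrochloride, CNOC.Cl
Why: Carbodiimide/HOBt amide coupling of a urethane-protected amino acid, which should not epimerise through an oxazolone, so the D-leucine stereocentre is carried over unchanged.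

Step 2
Reactants: 2 tert-butyl N-[(2R)-1-[methoxy(methyl)amino]-4-methyl-1-oxopentan-2-yl]carbamate; 3 dimethyl (1-diazo-2-oxopropyl)phosphonate (Ohira–Bestmann reagent)
Product: 5 tert-butyl N-[(3R)-5-methylhex-1-yn-3-yl]carbamate, via N-Boc-D-leucinal 4 (not isolated)
Conditions: i-Bu2AlH (2.2 equiv), CH2Cl2, −78 °C; MeOH, −78 → 0 °C; K2CO3 (3 equiv), 3 (1.5 equiv), 0 °C → rt; aq. potassium sodium tartrate
Reagents that add atoms: dimethyl (1-diazo-2-oxopropyl)phosphonate 3, COP(=O)(OC)C(=[N+]=[N-])C(C)=O
Why: Partial reduction of the Weinreb amide stops at aldehyde 4, and Seyferth–Gilbert homologation in its Ohira–Bestmann form (K2CO3/MeOH) converts it into the terminal alkyne in the same flask, so the configurationally labile α-amino aldehyde is never isolated.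

Step 3
Reactants: 5 tert-butyl N-[(3R)-5-methylhex-1-yn-3-yl]carbamate; 6 N-methoxy-N-methylacetamide
Product: 8 tert-butyl N-[(4R)-2-methyl-7-oxooct-5-yn-4-yl]carbamate, via dilithiated alkyne 7 (not isolated)
Conditions: n-BuLi (2.1 equiv), THF, −78 °C; 6 (1.3 equiv), −78 → −20 °C; AcOH (2.5 equiv) in THF, −78 °C
Reagents that add atoms: N-methoxy-N-methylacetamide 6, CON(C)C(C)=O
Why: Acylation of a lithium acetylide by a Weinreb amide, in which two equivalents of n-BuLi remove the carbamate N–H and the alkyne C–H, the chelated adduct prevents a second addition, and the cold acid quench keeps the released N,O-dimethylhydroxylamine from adding to the ynone.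

Step 4
Reactants: 8 tert-butyl N-[(4R)-2-methyl-7-oxooct-5-yn-4-yl]carbamate
Product: 9 (5R)-5-amino-7-methyloct-3-yn-2-one trifluoroacetate salt
Conditions: CF3CO2H/CH2Cl2 (1:4), 0 °C; concentrate, co-evaporate with toluene, use at once
Reagents that add atoms: trifluoroacetic acid, OC(=O)C(F)(F)F
Why: Acidolytic Boc removal should be fast at 0 °C, and keeping the amine protonated as its trifluoroacetate blocks aza-Michael addition to the ynone and leaves the stereocentre untouched.

Step 5
Reactants: 9 (5R)-5-amino-7-methyloct-3-yn-2-one trifluoroacetate salt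
Product: 11 (4R,5Z)-4-(2-methylpropyl)-5-(2-oxopropylidene)-1,3-oxazolidin-2-one, via ammonium carbamate 10 (not isolated)
Conditions: CO2 (1 atm), AgOAc (5 mol %), i-Pr2NEt (2.2 equiv), DMSO, 25 °C
Reagents that add atoms: carbon dioxide, O=C=O
Why: Silver-catalysed carboxylative cyclisation of a propargylic amine, in which the amine freed under CO2 is trapped as carbamate 10, its oxygen adds anti across the AgOAc-activated triple bond in a 5-exo-dig closure that is also the conjugate position of the ynone, and protodemetalation gives the Z-alkylidene, while i-Pr2NEt is too weak a base to open the product (either alkene geometry would serve in step 6).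

Step 6
Reactants: 11 (4R,5Z)-4-(2-methylpropyl)-5-(2-oxopropylidene)-1,3-oxazolidin-2-one
Product: 13 (5R)-3-acetyl-4-hydroxy-5-(2-methylpropyl)-1,5-dihydro-2H-pyrrol-2-one, via isocyanato diketonate 12 (not isolated)
Conditions: DBU (1.2 equiv), dry MeCN, 25 → 60 °C, N2; then cold 1 M HCl, EtOAc
Reagents that add atoms: none
Why: DBU removes the carbamate N–H of 11 and the nitrogen anion expels the ring oxygen (E1cB), which should be easy because the leaving group is an acetylacetone-type diketonate; this gives isocyanate 12. The central diketonate carbon (the future C3) then adds to the isocyanate carbon, forming C2–C3 and closing the pyrrolidine-2,4-dione by a five-membered attack on a digonal carbon (N=C inside the ring, C=O outside, allowed in either description), with the acetyl group in place from the start. Proton transfer from C3 gives the DBU-H+ salt of the strongly acidic tricarbonyl, the thermodynamic sink, and acid work-up releases 13. The closest known reaction type is the base-mediated rearrangement of 5-alkylidene oxazolidin-2-ones (from propargylic amines and CO2) into tetramic acids through an isocyanate, supported by the general C-carbamoylation of 1,3-dicarbonyl anions with isocyanates. No stereocentre is formed; C5 is carried over from D-leucine and should hold because 12 and the product are anions that resist a second deprotonation next to the carbonyl. The step needs C- over O-attack: O-attack only regenerates 11 reversibly, whereas C-attack is made irreversible by the tricarbonyl anion, and dry conditions keep the isocyanate from hydrolysis.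

Step 7
Reactants: 14 (E)-dodec-2-enoic acid
Product: 15 (E)-dodec-2-enoyl chloride
Conditions: (COCl)2 (1.3 equiv), DMF (cat.), CH2Cl2, 0 °C → rt; concentrate, use crude
Reagents that add atoms: oxalyl chloride, O=C(Cl)C(Cl)=O
Why: Acid chloride formation with oxalyl chloride under DMF catalysis (Vilsmeier-type activation) runs cold and without base, so the conjugated E double bond should neither migrate nor isomerise.

Step 8
Reactants: 13 (5R)-3-acetyl-4-hydroxy-5-(2-methylpropyl)-1,5-dihydro-2H-pyrrol-2-one; 15 (E)-dodec-2-enoyl chloride
Product: 17 reutericyclin C [(5R)-3-acetyl-1-[(2E)-dodec-2-enoyl]-4-hydroxy-5-(2-methylpropyl)-1,5-dihydro-2H-pyrrol-2-one], via dilithium salt 16 (not isolated)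
Conditions: n-BuLi (2.05 equiv), THF, −78 °C; 15 (1.1 equiv), −78 → −20 °C; 1 M HCl
Reagents that add atoms: (E)-dodec-2-enoyl chloride 15, CCCCCCCCC/C=C/C(Cl)=O
Why: N-Acylation of a lithiated lactam by an acid chloride, in which the first equivalent of n-BuLi gives the unreactive tricarbonyl enolate, the second removes the lactam N–H, and the nitrogen anion of 16 is the most nucleophilic site, so the enoyl chloride should be taken up at N1 at low temperature without disturbing C5.

Compound list
1 | N-Boc-D-leucine, (2R)-2-[(tert-butoxycarbonyl)amino]-4-methylpentanoic acid | CC(C)C[C@@H](NC(=O)OC(C)(C)C)C(=O)O | starting material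
2 | tert-butyl N-[(2R)-1-[methoxy(methyl)amino]-4-methyl-1-oxopentan-2-yl]carbamate | CC(C)C[C@@H](NC(=O)OC(C)(C)C)C(=O)N(C)OC | intermediate
3 | dimethyl (1-diazo-2-oxopropyl)phosphonate | COP(=O)(OC)C(=[N+]=[N-])C(C)=O | starting material
4 | N-Boc-D-leucinal, tert-butyl N-[(2R)-4-methyl-1-oxopentan-2-yl]carbamate | CC(C)C[C@@H](NC(=O)OC(C)(C)C)C=O | intermediate
5 | tert-butyl N-[(3R)-5-methylhex-1-yn-3-yl]carbamate | CC(C)C[C@@H](NC(=O)OC(C)(C)C)C#C | intermediate
6 | N-methoxy-N-methylacetamide | CON(C)C(C)=O | starting material
7 | dilithium salt of 5 (N-lithio carbamate, lithium acetylide) | [Li+].[Li+].CC(C)C[C@@H]([N-]C(=O)OC(C)(C)C)C#[C-] | intermediate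
8 | tert-butyl N-[(4R)-2-methyl-7-oxooct-5-yn-4-yl]carbamate | CC(C)C[C@@H](NC(=O)OC(C)(C)C)C#CC(C)=O | intermediate
9 | (5R)-5-amino-7-methyloct-3-yn-2-one trifluoroacetate salt | CC(C)C[C@@H]([NH3+])C#CC(C)=O.[O-]C(=O)C(F)(F)F | intermediate
10 | diisopropylethylammonium N-[(4R)-2-methyl-7-oxooct-5-yn-4-yl]carbamate | CC(C)C[C@@H](NC(=O)[O-])C#CC(C)=O.CC[NH+](C(C)C)C(C)C | intermediate
11 | (4R,5Z)-4-(2-methylpropyl)-5-(2-oxopropylidene)-1,3-oxazolidin-2-one | CC(=O)/C=C1\OC(=O)N[C@@H]1CC(C)C | intermediate
12 | DBU-H+ salt of the enolate of (5R)-5-isocyanato-7-methyloctane-2,4-dione | CC(=O)C=C([O-])[C@@H](CC(C)C)N=C=O.C1CCC2=[NH+]CCCN2CC1 | intermediate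
13 | (5R)-3-acetyl-4-hydroxy-5-(2-methylpropyl)-1,5-dihydro-2H-pyrrol-2-one | CC(=O)C1=C(O)[C@@H](CC(C)C)NC1=O | intermediate
14 | (E)-dodec-2-enoic acid | CCCCCCCCC/C=C/C(=O)O | starting material
15 | (E)-dodec-2-enoyl chloride | CCCCCCCCC/C=C/C(Cl)=O | intermediate
16 | dilithium salt of 13 (N-lithio lactam, lithium enolate) | [Li+].[Li+].CC(=O)C1=C([O-])[C@@H](CC(C)C)[N-]C1=O | intermediate
17 | reutericyclin C, (5R)-3-acetyl-1-[(2E)-dodec-2-enoyl]-4-hydroxy-5-(2-methylpropyl)-1,5-dihydro-2H-pyrrol-2-one | CCCCCCCCC/C=C/C(=O)N1C(=O)C(C(C)=O)=C(O)[C@H]1CC(C)C | target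

Total step count: 8. Longest linear sequence: 7 steps (steps 1 to 6 and step 8); step 7 prepares the acid chloride on the side.

Steps most likely to fail

Step 6 (key step). The ring opening may not be pulled through to C-closure if O-return outpaces C-attack. The nucleophilic amidine may add to the vinylogous carbamate, the isocyanate may be lost to oligomerisation, or vinylogous deprotonation at the stereocentre may erode the configuration. The fallback sets out from 1 and comes back at 13, building the ring by C-acylation of a preformed tetramic acid. Compound 1 is condensed with Meldrum's acid (EDC·HCl, DMAP, CH2Cl2, 0 °C) to tert-butyl N-[(2R)-1-(2,2-dimethyl-4,6-dioxo-1,3-dioxan-5-yl)-4-methyl-1-oxopentan-2-yl]carbamate F1. Heating F1 in EtOAc should expel acetone and CO2 and close tert-butyl (2R)-2-(2-methylpropyl)-3,5-dioxopyrrolidine-1-carboxylate F2. Acetylation at C3 with AcOH, DCC and DMAP (O-acylation followed by DMAP-mediated O-to-C acyl shift) should give tert-butyl (2R)-4-acetyl-3-hydroxy-2-(2-methylpropyl)-5-oxo-2,5-dihydro-1H-pyrrole-1-carboxylate F3, and CF3CO2H in CH2Cl2 removes the Boc group to give 13.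

Step 5. Once the ammonium salt is neutralised, intermolecular aza-Michael addition of the amine to the ynone, or base-induced alkyne–allene isomerisation through the propargylic C–H, may outrun CO2 capture and lead to oligomers or loss of configuration. The fallback sets out from 8 and comes back at 11, leaving out 9 and 10, with the tert-butyl carbamate itself as the carbonyl donor. With Ph3PAuNTf2 (about 5 mol %) in CH2Cl2 at rt the carbamate carbonyl oxygen should add 5-exo-dig to the activated alkyne, the tert-butyl group leaves as 2-methylpropene, and protodeauration gives 11. This cyclisation is established for N-Boc propargylic amines and never exposes a free amine. No new compound arises on this path (F0).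

Step 8. O-Acylation of the tricarbonyl anion, incomplete N-lithiation, or base-mediated epimerisation at C5 in the dianion may compete with N-acylation. The fallback sets out from 13 and comes back at 17, replacing the dianion by neutral silyl-transfer acylation. Compound 13 is persilylated with N,O-bis(trimethylsilyl)acetamide (MeCN, 60 °C) to (5R)-3-acetyl-5-(2-methylpropyl)-1-(trimethylsilyl)-4-[(trimethylsilyl)oxy]-1,5-dihydro-2H-pyrrol-2-one F4. The N-silyl lactam is then acylated by 15 (toluene, 60–80 °C, loss of Me3SiCl), a known reactivity of N-silyl amides, and mild aqueous work-up should cleave the silyl enol ether to give 17.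

Further compounds
F1 | step 6 | tert-butyl N-[(2R)-1-(2,2-dimethyl-4,6-dioxo-1,3-dioxan-5-yl)-4-methyl-1-oxopentan-2-yl]carbamate | CC(C)C[C@@H](NC(=O)OC(C)(C)C)C(=O)C1C(=O)OC(C)(C)OC1=O
F2 | step 6 | tert-butyl (2R)-2-(2-methylpropyl)-3,5-dioxopyrrolidine-1-carboxylate | CC(C)C[C@@H]1C(=O)CC(=O)N1C(=O)OC(C)(C)C
F3 | step 6 | tert-butyl (2R)-4-acetyl-3-hydroxy-2-(2-methylpropyl)-5-oxo-2,5-dihydro-1H-pyrrole-1-carboxylate | CC(C)C[C@@H]1C(O)=C(C(C)=O)C(=O)N1C(=O)OC(C)(C)C
F0 | step 5 | none | none
F4 | step 8 | (5R)-3-acetyl-5-(2-methylpropyl)-1-(trimethylsilyl)-4-[(trimethylsilyl)oxy]-1,5-dihydro-2H-pyrrol-2-one | CC(=O)C1=C(O[Si](C)(C)C)[C@@H](CC(C)C)N([Si](C)(C)C)C1=O
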